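One percent of the substrate charged is the unit of the readings below, and one side product A counts as two in it.

in all of them: substrate 0.20 M

|  | first nucleophile | second nucleophile | remark | time |
|---|---|---|---|---|
| eta | 0.14 M | 0.80 M (fed, over 30 s) | the very flask that is asked about, followed so far; the fed solution adds 0.25 times the starting volume |  |
| gamma | 0.28 M | 0.80 M (fed, over 30 s) | run made earlier; the fed solution adds 0.25 times the starting volume |  |
| flask | 0.140 M | 0.800 M (fed, over 30 s) | the fed solution adds 0.25 times the starting volume | 15 min |

eta run (percent of the substrate charged)

| time / s | substrate / % | target / % | side product A / % |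
|---|---|---|---|
| 10.0 | 13.3 | 61.0 | 20.2 |
| 15.0 | 5.5 | 58.6 | 24.2 |
| 30.0 | 1.1 | 57.7 | 25.2 |
| 60.0 | 0.6 | 56.9 | 25.7 |
| 120 | 0 | 58.5 | 26.5 |

gamma run (percent of the substrate charged)

| time / min | substrate / % | target / % | side product A / % |
|---|---|---|---|
| 0.500 | 1.1 | 73.3 | 26.1 |
| 1.50 | 0 | 72.2 | 24.4 |
| 3.00 | 0 | 73.1 | 23.4 |
| 4.00 | 0 | 75.8 | 24.5 |
| 6.00 | 0 | 75.3 | 23.7 |

(scatter of a reading: 1 percentage point)

- percentages count the substrate that a species holds: one side product A counts as two
- every charge counts on the volume at the start, and the solution that is fed holds the whole dose
- the analysis behind the earlier runs scatters by 1 percentage point, standard deviation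
- the reaction counts as stopped when no species that holds the substrate changes by six tenths of a point or more over the second half of the time

- the state of affairs at 15 min: stopped, and by what, or still going (the second nucleophile has run out first / it is still moving / forward and back rates have come level / all of the substrate has reacted)
- conversion of substrate at 15 min
- amount of target at 15 min, in percent of the substrate charged
- amount of side product A at 15 min, in percent of the substrate charged
- amount of target if the flask were left three thousand times as long, in percent of the substrate charged

In the eta flask, target plus half of side product A stays close to one value, set by the charges: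

target + side product A / 2 = 71.1% at 10.0 s, 69.8% at 60.0 s

ceiling = [first nucleophile] / [substrate], as charged = 0.140 M / 0.20 M = 70.0%

This ceiling is the most that target plus half of side product A can reach, in percent of the substrate charged. In the eta flask, first nucleophile is the limiting reagent for these two products.

The target curve of the eta flask starts steeply, with a mean slope of 0.0122 M s⁻¹ over the first 10.0 s. The knee lies at or before that reading: target stands at 61.0%, and the sum stands 1.1 percentage points from the ceiling, with a scatter of 1 point on each reading. On the ceiling, target loses half of what side product A gains. From 30.0 s on, side product A reads 25.8% on average, so the level of target follows: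

level = ceiling − side product A / 2 = 57.1%

Substrate falls from 5.5% at 15.0 s to 1.1% at 30.0 s, a read half-life of 6.46 s. That is short against 15 min, so the eta flask should stand at this level by then.

The forecast, slightly above this level, gives all of the substrate has reacted, conversion 100%, target 57.5%, side product A 26% and 57.5% much later, since “with it both routes stop”.

The eta flask gives all of the substrate has reacted, with conversion 100%, target 57.3%, side product A 25.4%, and 57.3% of target in the long run.

    second nucleophile + intermediate → other capture product (k = 7.43 L mol⁻¹ s⁻¹)
    substrate ⇌ intermediate (K = 0.280, k = 0.197 s⁻¹)
    intermediate → side product B (k = 0.0345 s⁻¹)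
    substrate + target → side product A (k = 0.368 L mol⁻¹ s⁻¹)
    first nucleophile + intermediate → target (k = 379 L mol⁻¹ s⁻¹)

In the eta flask, target plus half of side product A comes to 70.0% against the ceiling of 70.0%, and 0.051% of its first nucleophile is left at 15.0 min. The neighbour flask with 0.084 M of first nucleophile has a ceiling of 42.0%. Its target of 30.5% and side product A of 23.1% give a sum of 42.0%, and its first nucleophile stands at 0%.

Readings and results were generated by integration for an exercise.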